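**Strategy**

The benzene ring is built rather than bought: cutting C3a–C4 and C5–C6 leaves a chiral 2,3-dihydrofuran that comes from 2-deoxy-D-ribose with the trans C2/C3 pair already in place. The key step exploits the substitution pattern of the benzene ring: O1 on C7a and the hydroxyl on C6 are meta, and the C5 acetyl lies ortho to C6 and para to C7a, which is what a 1,1,3-trioxygenated diene imprints on an acetylenic ketone. One cycloaddition–aromatisation of but-3-yn-2-one with a silyl ketene acetal diene (ring enol ether C3a=C7a conjugated to exocyclic C7=C6, allylic C3 silyl ether, C2 isopropenyl) gives the whole 5-acetyl-6-hydroxy-2,3-dihydrobenzofuran core.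

Key step: step 9

Assumption: the hemiketal carbon of the Claisen adduct, the exocyclic C=C geometry of the ylidene ester and the ketene acetal geometry of the diene are written as unspecified or single isomers; all three elements vanish in the arene, so isomer mixtures are carried forward.

**Route**

Step 1
Reactants: 1 2-deoxy-D-ribose (written open-chain; reacts as the furanose hemiacetal)
Product: 2 2-deoxy-D-ribono-1,4-lactone [(4S,5R)-4-hydroxy-5-(hydroxymethyl)oxolan-2-one]
Conditions: Br2, H2O, rt, dark; evaporation
Reagents that add atoms: none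
Why: Bromine-water oxidation of an aldose hemiacetal to the aldono-1,4-lactone touches only the anomeric carbon, so both carbinol stereocentres of the sugar are carried over unchanged.

Step 2
Reactants: 2 2-deoxy-D-ribono-1,4-lactone
Product: 4 (2S,3S)-3-hydroxy-5-oxooxolane-2-carboxylic acid, via aldehyde 3 (not isolated)
Conditions: TEMPO (cat.), PhI(OAc)2, MeCN/H2O, rt
Reagents that add atoms: water, O
Why: Oxoammonium (TEMPO/PhI(OAc)2) oxidation should take the primary alcohol through aldehyde 3 and its hydrate to the acid while the more hindered secondary hydroxyl is left, the selectivity used for uronic acids from partly protected sugars; no base is present and no stereocentre is touched.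

Step 3
Reactants: 4 (2S,3S)-3-hydroxy-5-oxooxolane-2-carboxylic acid
Product: 5 tert-butyldimethylsilyl (2S,3S)-3-[(tert-butyldimethylsilyl)oxy]-5-oxooxolane-2-carboxylate
Conditions: TBSCl, imidazole, DMF, rt
Reagents that add atoms: tert-butyl(chloro)dimethylsilane, CC(C)(C)[Si](C)(C)Cl
Why: Imidazole-promoted silylation should cap the secondary hydroxyl as its silyl ether and the acid as a silyl ester, the latter being a precursor of the acyl chloride under neutral conditions.

Step 4
Reactants: 5 bis-silylated lactone acid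
Product: 7 (4S,5S)-5-acetyl-4-[(tert-butyldimethylsilyl)oxy]oxolan-2-one, via acid chloride 6 (not isolated)
Conditions: (COCl)2, DMF (cat.), CH2Cl2, 0 °C to rt; evaporation; then Me2Zn, Pd(PPh3)4 (cat.), THF, 0 °C to rt
Reagents that add atoms: dimethylzinc, C[Zn]C; oxalyl chloride, O=C(Cl)C(=O)Cl (chlorine of intermediate 6 only)
Why: The silyl ester should exchange with the chloroiminium species from DMF and oxalyl chloride to give acyl chloride 6 without free HCl, and Negishi acylation then stops at the methyl ketone because dimethylzinc attacks neither the lactone nor the product ketone and is neither basic nor reducing enough to disturb the α-acyloxy carbon.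

Step 5
Reactants: 7 methyl ketone
Product: 8 (4S,5R)-4-[(tert-butyldimethylsilyl)oxy]-5-(prop-1-en-2-yl)oxolan-2-one
Conditions: Zn, CH2Br2, TiCl4 (preformed reagent), THF/CH2Cl2, 0 °C to rt
Reagents that add atoms: dibromomethane, BrCBr
Why: Takai–Lombardo methylenation is non-basic and selective for ketones over lactones, so the isopropenyl group should form without epimerising the adjacent oxygen-bearing carbon or eliminating the β-silyloxy group.

Step 6
Reactants: 8 isopropenyl lactone; 9 methyl acetate
Product: 11 methyl 2-[(4S,5R)-4-[(tert-butyldimethylsilyl)oxy]-2-hydroxy-5-(prop-1-en-2-yl)oxolan-2-yl]acetate, via lithium enolate of methyl acetate 10 (not isolated)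
Conditions: LiN(iPr)2, 9, THF, −78 °C; then 8, −78 °C; AcOH quench
Reagents that add atoms: lithium diisopropylamide, [Li+].CC(C)[N-]C(C)C (lithium of intermediate 10 only)
Why: Claisen-type addition of an ester enolate to a lactone carbonyl stops after one addition because the tetrahedral lithium alkoxide persists at −78 °C, and protonation should give the hemiketal (ring form of the γ-hydroxy-β-keto ester) as an anomer mixture of no consequence.

Step 7
Reactants: 11 hemiketal
Product: 12 methyl (2E)-2-[(4S,5R)-4-[(tert-butyldimethylsilyl)oxy]-5-(prop-1-en-2-yl)oxolan-2-ylidene]acetate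
Conditions: PPTS (cat.), 4 Å molecular sieves, toluene, 50 °C
Reagents that add atoms: none
Why: Acid-catalysed cyclodehydration of a γ-hydroxy-β-keto ester to a 2-alkylidene tetrahydrofuran (a vinylogous carbonate) removes water towards the acidic hydrogen next to the ester, and since neither the C4–O nor the C5–O bond is broken both stereocentres are retained.

Step 8
Reactants: 12 ylidene ester
Product: 14 tert-butyl({(2R,3S)-5-[(Z)-2-methoxy-2-(trimethylsilyloxy)ethenyl]-2-(prop-1-en-2-yl)-2,3-dihydrofuran-3-yl}oxy)dimethylsilane, via lithium dienolate 13 (not isolated)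
Conditions: Me3SiCl, THF, −78 °C, LiN(iPr)2 added last (in situ quench); evaporation, pentane, filtration under Ar, high vacuum; used at once
Reagents that add atoms: chlorotrimethylsilane, C[Si](C)(C)Cl; lithium diisopropylamide, [Li+].CC(C)[N-]C(C)C (lithium of intermediate 13 only)
Why: γ-Deprotonation of a 3-alkoxy-2-enoate with O-silylation is the standard entry to 1-alkoxy-1-silyloxy-3-oxy-dienes, and having the silyl chloride present from the start should trap dienolate 13 before it can expel the β-silyloxy group; C2 and C3 are not involved.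

Step 9
Reactants: 14 dienyl silyl ketene acetal; 15 but-3-yn-2-one
Product: 18 1-[(2R,3S)-3-[(tert-butyldimethylsilyl)oxy]-6-hydroxy-2-(prop-1-en-2-yl)-2,3-dihydro-1-benzofuran-5-yl]ethan-1-one, via cyclohexa-1,4-diene cycloadduct 16 (not isolated), via aryl trimethylsilyl ether 17 (not isolated)
Conditions: toluene, −20 °C to rt, amine-free; then aq. citric acid/THF, 0 °C
Reagents that add atoms: none
Why: The electron-rich diene C3a=C7a–C7=C6 adds across the triple bond of 15 in an asynchronous (4+2) process in which C3a–C4 forms ahead of C5–C6, giving cyclohexa-1,4-diene 16, which loses methanol across C3a–H/C6–OMe to aryl silyl ether 17, and mild acid then hydrolyses the aryl O–Si bond to the hydrogen-bonded phenol 18. The closest known reaction type is the Diels–Alder/aromatisation synthesis of acylresorcinols from 1-alkoxy-1-silyloxy-3-oxy-1,3-dienes and acetylenic ketones. The six-membered carbocycle is closed intermolecularly by the cycloaddition itself, both ring bonds in one operation (in the stepwise limit a 6-exo-trig collapse of the allenolate carbon C5 onto the oxocarbenium carbon C6). No stereocentre is created, since the sp3 centres C3a and C6 of 16 are erased on aromatisation and C2 and C3 are spectators, so the facial course is irrelevant. Only regiochemistry is needed, and it is set by polarity matching: C3a, the terminus vinylogous to the ketene acetal oxygens and to O1, attacks the β-carbon of the ynone, which places the acetyl on C5, ortho to the C6 oxygen and para to C7a. The isopropenyl group is neither a diene nor an activated dienophile, and the absence of amine and of strong acid should keep the ynone from oligomerising and the allylic C3 silyl ether from ionising.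

Step 10
Reactants: 18 silyl ether phenol
Product: 19 1-[(2R,3S)-3,6-dihydroxy-2-(prop-1-en-2-yl)-2,3-dihydro-1-benzofuran-5-yl]ethan-1-one
Conditions: Bu4NF, AcOH, THF, 0 °C
Reagents that add atoms: none
Why: Fluoride desilylation buffered with acetic acid should free the benzylic alcohol without forming the phenoxide, which could otherwise expel the para-benzylic oxygen; the C3–O bond is not broken.

Step 11
Reactants: 20 3-methylfuran-2(5H)-one
Product: 21 (2Z)-4-chloro-2-methylbut-2-enoyl chloride
Conditions: SOCl2, ZnCl2 (cat.), 60 °C; short-path distillation under reduced pressure; used fresh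
Reagents that add atoms: thionyl chloride, O=S(Cl)Cl
Why: Lewis-acid-catalysed lactone opening with thionyl chloride (the γ-butyrolactone to 4-chlorobutanoyl chloride reaction) should put chloride on the allylic CH2 and turn the carboxylate into the acyl chloride, the ring-imposed cis relation of carbonyl and CH2 becoming the Z alkene.

Step 12
Reactants: 19 diol; 21 (2Z)-4-chloro-2-methylbut-2-enoyl chloride
Product: 22 (2R,3S)-5-acetyl-6-hydroxy-2-(prop-1-en-2-yl)-2,3-dihydro-1-benzofuran-3-yl (2Z)-4-chloro-2-methylbut-2-enoate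
Conditions: pyridine, CH2Cl2, −20 °C to 0 °C
Reagents that add atoms: none
Why: Acylation with an acyl chloride and pyridine (Einhorn conditions) should take the secondary alcohol in preference to the phenol, which is hydrogen-bonded to the ortho acetyl group and much less nucleophilic, and C3 keeps its configuration because its C–O bond is not broken.

Step 13
Reactants: 22 chloro ester
Product: 23 (2R,3S)-5-acetyl-6-hydroxy-2-(prop-1-en-2-yl)-2,3-dihydro-1-benzofuran-3-yl (2Z)-4-(acetyloxy)-2-methylbut-2-enoate (target)
Conditions: CsOAc, AcOH (buffer), DMF, rt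
Reagents that add atoms: cesium acetate, [Cs+].CC(=O)[O-]
Why: SN2 displacement of the primary allylic chloride by a cesium carboxylate in a dipolar aprotic solvent should install the acetate without ever exposing a free Z γ-hydroxy ester (which would lactonise), and the acetic acid buffer keeps the phenol protonated.

**Compound list**

1 | 2-deoxy-D-ribose | O=CC[C@H](O)[C@@H](CO)O | starting material
2 | 2-deoxy-D-ribono-1,4-lactone, (4S,5R)-4-hydroxy-5-(hydroxymethyl)oxolan-2-one | O=C1C[C@H](O)[C@@H](CO)O1 | intermediate
3 | (2S,3S)-3-hydroxy-5-oxooxolane-2-carbaldehyde (not isolated) | O=C1C[C@H](O)[C@@H](C=O)O1 | intermediate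
4 | (2S,3S)-3-hydroxy-5-oxooxolane-2-carboxylic acid | O=C1C[C@H](O)[C@@H](C(=O)O)O1 | intermediate
5 | tert-butyldimethylsilyl (2S,3S)-3-[(tert-butyldimethylsilyl)oxy]-5-oxooxolane-2-carboxylate | O=C1C[C@H](O[Si](C)(C)C(C)(C)C)[C@@H](C(=O)O[Si](C)(C)C(C)(C)C)O1 | intermediate
6 | (2S,3S)-3-[(tert-butyldimethylsilyl)oxy]-5-oxooxolane-2-carbonyl chloride (not isolated) | O=C1C[C@H](O[Si](C)(C)C(C)(C)C)[C@@H](C(=O)Cl)O1 | intermediate
7 | (4S,5S)-5-acetyl-4-[(tert-butyldimethylsilyl)oxy]oxolan-2-one | O=C1C[C@H](O[Si](C)(C)C(C)(C)C)[C@@H](C(C)=O)O1 | intermediate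
8 | (4S,5R)-4-[(tert-butyldimethylsilyl)oxy]-5-(prop-1-en-2-yl)oxolan-2-one | O=C1C[C@H](O[Si](C)(C)C(C)(C)C)[C@@H](C(C)=C)O1 | intermediate
9 | methyl acetate | COC(C)=O | starting material
10 | lithium 1-methoxyethen-1-olate (not isolated) | [Li+].C=C([O-])OC | intermediate
11 | methyl 2-[(4S,5R)-4-[(tert-butyldimethylsilyl)oxy]-2-hydroxy-5-(prop-1-en-2-yl)oxolan-2-yl]acetate (anomer mixture) | COC(=O)CC1(O)C[C@H](O[Si](C)(C)C(C)(C)C)[C@@H](C(C)=C)O1 | intermediate
12 | methyl (2E)-2-[(4S,5R)-4-[(tert-butyldimethylsilyl)oxy]-5-(prop-1-en-2-yl)oxolan-2-ylidene]acetate | COC(=O)/C=C1\C[C@H](O[Si](C)(C)C(C)(C)C)[C@@H](C(C)=C)O1 | intermediate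
13 | lithium dienolate of 12, γ-deprotonated at C3a (not isolated) | [Li+].C=C(C)[C@H]1OC(/C=C(/OC)[O-])=C[C@@H]1O[Si](C)(C)C(C)(C)C | intermediate
14 | tert-butyl({(2R,3S)-5-[(Z)-2-methoxy-2-(trimethylsilyloxy)ethenyl]-2-(prop-1-en-2-yl)-2,3-dihydrofuran-3-yl}oxy)dimethylsilane | C=C(C)[C@H]1OC(/C=C(/OC)O[Si](C)(C)C)=C[C@@H]1O[Si](C)(C)C(C)(C)C | intermediate
15 | but-3-yn-2-one | C#CC(C)=O | starting material
16 | 1-[(2R,3S)-3-[(tert-butyldimethylsilyl)oxy]-6-methoxy-2-(prop-1-en-2-yl)-6-(trimethylsilyloxy)-2,3,3a,6-tetrahydro-1-benzofuran-5-yl]ethan-1-one (not isolated) | C=C(C)[C@H]1OC2=CC(OC)(O[Si](C)(C)C)C(C(C)=O)=CC2[C@@H]1O[Si](C)(C)C(C)(C)C | intermediate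
17 | 1-[(2R,3S)-3-[(tert-butyldimethylsilyl)oxy]-2-(prop-1-en-2-yl)-6-(trimethylsilyloxy)-2,3-dihydro-1-benzofuran-5-yl]ethan-1-one (not isolated) | C=C(C)[C@H]1Oc2cc(O[Si](C)(C)C)c(C(C)=O)cc2[C@@H]1O[Si](C)(C)C(C)(C)C | intermediate
18 | 1-[(2R,3S)-3-[(tert-butyldimethylsilyl)oxy]-6-hydroxy-2-(prop-1-en-2-yl)-2,3-dihydro-1-benzofuran-5-yl]ethan-1-one | C=C(C)[C@H]1Oc2cc(O)c(C(C)=O)cc2[C@@H]1O[Si](C)(C)C(C)(C)C | intermediate
19 | 1-[(2R,3S)-3,6-dihydroxy-2-(prop-1-en-2-yl)-2,3-dihydro-1-benzofuran-5-yl]ethan-1-one | C=C(C)[C@H]1Oc2cc(O)c(C(C)=O)cc2[C@@H]1O | intermediate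
20 | 3-methylfuran-2(5H)-one | CC1=CCOC1=O | starting material
21 | (2Z)-4-chloro-2-methylbut-2-enoyl chloride | O=C(Cl)/C(C)=C\CCl | intermediate
22 | (2R,3S)-5-acetyl-6-hydroxy-2-(prop-1-en-2-yl)-2,3-dihydro-1-benzofuran-3-yl (2Z)-4-chloro-2-methylbut-2-enoate | C=C(C)[C@H]1Oc2cc(O)c(C(C)=O)cc2[C@@H]1OC(=O)/C(C)=C\CCl | intermediate
23 | (2R,3S)-5-acetyl-6-hydroxy-2-(prop-1-en-2-yl)-2,3-dihydro-1-benzofuran-3-yl (2Z)-4-(acetyloxy)-2-methylbut-2-enoate | C=C(C)[C@H]1Oc2cc(O)c(C(C)=O)cc2[C@@H]1OC(=O)/C(C)=C\COC(C)=O | target

**Step count and risks**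

Total step count: 13. Longest linear sequence: 12 steps (steps 1–10, 12 and 13); step 11 is a one-step side branch.

Steps most likely to fail:

1. Step 9. The diene may add to the ynone through C7 as a Michael donor, or trigger oligomerisation of the ynone, instead of closing the ring. On the acidic work-up the doubly activated C3–O bond may also ionise, with loss of silanol and aromatisation of the oxygen ring. Fallback: an ionic Michael–Claisen benzannulation that forms the same two bonds without a silyl ketene acetal or an ynone. It sets out from 12. Its lithium dienolate 13 (LiN(iPr)2, THF, −78 °C) should add through C3a to commercial (E)-4-methoxybut-3-en-2-one to give the Michael adduct methyl (2E)-2-[(4S,5R)-4-[(tert-butyldimethylsilyl)oxy]-3-(1-methoxy-3-oxobutyl)-5-(prop-1-en-2-yl)oxolan-2-ylidene]acetate F1. On warming, the ketone enolate carbon C5 of F1 should close onto the ester carbonyl C6 (Dieckmann-type, loss of methoxide) to give the 5-acetyl-4-methoxy-tetrahydrobenzofuran-6-one F2. F2 should eliminate methanol and tautomerise to phenol 18, where the fallback rejoins the route.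

2. Step 8. The lithium dienolate may expel the β-silanolate (E1cB) and tautomerise to a 2,5-disubstituted furan, or the allylic silyl ether of the finished diene may ionise on traces of acid. Fallback: carry the C3 oxygen as an oxido group, which cannot leave. It sets out from 12. Bu4NF/AcOH should give the hydroxy ylidene ester F3. LiN(iPr)2 (2.2 equiv) with Me3SiCl (2.5 equiv) at −78 °C should then take F3 through the dilithium alkoxide–dienolate F4 to the bis(trimethylsilyl) diene F5. F5 and 15 should give the cycloadduct F6 and, after loss of methanol, the aryl bis(trimethylsilyl) ether F7. The acidic work-up cleaves both silyl ethers and the sequence returns at 19, so step 10 falls away.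

3. Step 12. The phenol may be acylated in competition, the Z geometry may be lost through a vinylketene or through chloride addition–elimination, and the benzylic alcohol may ionise towards the benzofuran. Fallback: attach a saturated acyl group first and build the Z alkene afterwards. It sets out from 19. Steglich esterification (DCC, cat. DMAP, CH2Cl2, 0 °C) with 2-[bis(2,2,2-trifluoroethoxy)phosphoryl]propanoic acid F8 (from its commercial ethyl ester, LiOH, THF/H2O, 0 °C) should give the phosphonate ester F9. Still–Gennari olefination of F9 with commercial 2-oxoethyl acetate (KN(SiMe3)2, two equivalents because the phenol takes up the first, 18-crown-6, THF, −78 °C) should form the Z trisubstituted alkene with the acetoxy group already in place. It returns directly at 23, bypassing steps 11–13.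

**Further compounds**

F1 | step 9 | methyl (2E)-2-[(4S,5R)-4-[(tert-butyldimethylsilyl)oxy]-3-(1-methoxy-3-oxobutyl)-5-(prop-1-en-2-yl)oxolan-2-ylidene]acetate | COC(=O)/C=C1\C(C(OC)CC(C)=O)[C@H](O[Si](C)(C)C(C)(C)C)[C@@H](C(C)=C)O1
F2 | step 9 | (2R,3S)-5-acetyl-3-[(tert-butyldimethylsilyl)oxy]-4-methoxy-2-(prop-1-en-2-yl)-3,3a,4,5-tetrahydro-1-benzofuran-6(2H)-one | C=C(C)[C@H]1OC2=CC(=O)C(C(C)=O)C(OC)C2[C@@H]1O[Si](C)(C)C(C)(C)C
F3 | step 8 | methyl (2E)-2-[(4S,5R)-4-hydroxy-5-(prop-1-en-2-yl)oxolan-2-ylidene]acetate | COC(=O)/C=C1\C[C@H](O)[C@@H](C(C)=C)O1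
F4 | step 8 | dilithium alkoxide–dienolate of F3 | [Li+].[Li+].C=C(C)[C@H]1OC(/C=C(/OC)[O-])=C[C@@H]1[O-]
F5 | step 8 | {[(2R,3S)-5-[(Z)-2-methoxy-2-(trimethylsilyloxy)ethenyl]-2-(prop-1-en-2-yl)-2,3-dihydrofuran-3-yl]oxy}trimethylsilane | C=C(C)[C@H]1OC(/C=C(/OC)O[Si](C)(C)C)=C[C@@H]1O[Si](C)(C)C
F6 | step 8 | 1-[(2R,3S)-6-methoxy-2-(prop-1-en-2-yl)-3,6-bis(trimethylsilyloxy)-2,3,3a,6-tetrahydro-1-benzofuran-5-yl]ethan-1-one | C=C(C)[C@H]1OC2=CC(OC)(O[Si](C)(C)C)C(C(C)=O)=CC2[C@@H]1O[Si](C)(C)C
F7 | step 8 | 1-[(2R,3S)-2-(prop-1-en-2-yl)-3,6-bis(trimethylsilyloxy)-2,3-dihydro-1-benzofuran-5-yl]ethan-1-one | C=C(C)[C@H]1Oc2cc(O[Si](C)(C)C)c(C(C)=O)cc2[C@@H]1O[Si](C)(C)C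
F8 | step 12 | 2-[bis(2,2,2-trifluoroethoxy)phosphoryl]propanoic acid | CC(C(=O)O)P(=O)(OCC(F)(F)F)OCC(F)(F)F
F9 | step 12 | (2R,3S)-5-acetyl-6-hydroxy-2-(prop-1-en-2-yl)-2,3-dihydro-1-benzofuran-3-yl 2-[bis(2,2,2-trifluoroethoxy)phosphoryl]propanoate | C=C(C)[C@H]1Oc2cc(O)c(C(C)=O)cc2[C@@H]1OC(=O)C(C)P(=O)(OCC(F)(F)F)OCC(F)(F)F
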